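# Proposed synthesis of 3,5,7,3',4'-pentahydroxy-6,8-dimethoxyflavone (15)

## Analysis of the target

The target is a flavonol, a 2-aryl-3-hydroxy-4H-chromen-4-one in which every carbon of the benzo ring A bears a substituent (C5 OH, C6 OMe, C7 OH, C8 OMe), the pyranone ring C carries the C3 hydroxyl and the C4 carbonyl, and ring B is a 3',4'-catechol attached to C2. It has no stereocenters and is flat and achiral, so the problem is one of regiochemistry and of telling seven oxygens apart. Five hydroxyls (C3, C5, C7, C3', C4') must end up free beside two methyl ethers (C6, C8); the methyl ethers therefore have to arrive with a starting material, and the other oxygens have to travel under a group that comes off without touching them. The free flavonol and the catechol are oxidised by air in base, and the pyranone can be opened at C2 by strong nucleophiles, so the hydroxyls should be uncovered last and under neutral conditions. The difficulty lies in ring A: routes that begin from an ortho-hydroxyaryl ketone need a pentaoxygenated benzene in which the C5 and C8a oxygens are already told apart. The feature used here is that ring A, seen from C4a, is locally symmetric: C5 and C8a are mirror images across the C4a–C7 axis, and C6, C7 and C8 carry the methoxy/oxygen/methoxy pattern of a syringyl group. If the C5 and C8a oxygens are replaced by bromine, ring A together with C4 becomes a 2,6-dibromosyringoyl unit whose brominated carbons are the only two hydrogen-bearing positions of syringic acid. Either bromine can then become O1 while the other is kept as the handle for the C5 hydroxyl.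

## Retrosynthetic reasoning

**15 to 14 (four benzyl C–O bonds).** The last operation should only uncover hydroxyls. Target 15 is traced to its tetrabenzyl ether 14, in which the C5 hydroxyl is already free and hydrogen-bonded to the C4 carbonyl, and the C6 and C8 methyl ethers are in place. Benzyl is chosen because one hydrogenolysis removes all four groups under neutral conditions. That step tolerates no aryl halide, so the C5 oxygen has to be set before it.

**14 to 13 (C5–O).** The C5 hydroxyl of 14 is disconnected to the C5–Br bond of 13. An oxygen cannot be carried at C5 through ring closure, because the closure needs a leaving group on both ortho carbons of the aroyl ring. The bromine left over sits peri to the C4 carbonyl, which can hold the CuI catalyst close to it and also activates the position. The forward step must exchange a hindered aryl bromide for hydroxyl without destroying the pyranone.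

**13 to 12 (O1–C8a, the key disconnection).** Ring C of 13 is opened at O1–C8a, not at O1–C2 or C2–C3 as in the classical flavonol routes. This turns ring A into an aroyl group with a bromine on each ortho carbon and a mirror plane through C4a and C7. The precursor is the 2-benzyloxy-1,3-diketone 12. The gain is that the two ortho positions never have to be differentiated, since whichever C–Br bond reacts, the same flavone results. The forward reaction must make the enol oxygen of 12 displace an unactivated bromide on an electron-rich ring, which calls for catalysis by CuI.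

**12 to 5 and 10 (C3–C4).** Diketone 12 is cut between C3 and C4 into acid chloride 5 and ketone 10, which reacts as its enolate 11. This divides the molecule into a ring A half and a ring B half of similar size. It also brings the C3 oxygen in with 10 as a benzyl ether at the final oxidation level, so no late oxidation at C3 is needed. The forward step is a Claisen-type C-acylation with a hindered aroyl chloride.

**5 to 4 to 3 to 1 (two C–Br bonds, one O–benzyl bond).** Acid chloride 5 comes from acid 4. The two C–Br bonds of 4 go back to the two ring C–H bonds of 3, the benzyl ether of syringic acid 1. These are the only ring hydrogens of 3, each ortho to one methoxyl and para to the other, so halogenation has no other site. The phenol is benzylated first because a free para-hydroxy acid would be prone to oxidation and to loss of the carboxyl under electrophilic halogenation. Benzyl ester 2 forms on the way and is saponified in the same flask.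

**10 to 8 and 7, 7 to 6 (aryl–carbonyl bond).** Ketone 10 is cut at the bond between ring B and the carbonyl carbon (the future C2). This gives aryllithium 9, made from bromide 8, and Weinreb amide 7, made from acid chloride 6. The cut delivers C2 and C3 with the C3 benzyloxy group already attached, so the oxygen on C3 never has to be introduced by an α-oxidation.

## Alternatives that were turned down

Alternative 1: The disconnection is the C3–C4 bond at the dihydroflavonol oxidation level. In the forward direction a triazolium-derived N-heterocyclic carbene would convert the aryl aldehyde of 2-[3,5-bis(benzyloxy)-2-formyl-4,6-dimethoxyphenoxy]-2-[3,4-bis(benzyloxy)phenyl]acetaldehyde A2 into an acyl anion equivalent. This adds to the aliphatic aldehyde in a crossed intramolecular benzoin reaction and should give trans-5,7-bis(benzyloxy)-2-[3,4-bis(benzyloxy)phenyl]-3-hydroxy-6,8-dimethoxychroman-4-one A1.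

- For: the closure is metal-free and mild, all seven oxygens are in place before the ring forms, and no hindered carbon–halogen bond has to be exchanged afterwards. On that last point it is stronger than the chosen route.
- Against: the polarity it needs runs against the natural preference. The carbene adds more readily to the unhindered aliphatic aldehyde of A2 than to the aryl aldehyde flanked by two ortho oxygens, and the wrong acyl anion would close the ring with the carbonyl at C3 and the hydroxyl at C4.
- Against: A2 is an enolisable α-aryl-α-aryloxy aldehyde prone to self-condensation. Making it requires alkylating one of two equivalent ring A phenols and benzylating the other, which is the desymmetrisation the chosen route avoids.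
- Against: A1 sits at the wrong oxidation level. Its two stereocenters are made only to be erased by dehydrogenation of a base-sensitive β-hydroxy ketone, with debenzylation still to follow.
- Comparison: the chosen route offers a precursor built from a symmetric acid by standard reactions and a ring closure that raises no question of regiochemistry or polarity.

Alternative 2: The disconnection is the C2=C3 double bond. In the forward direction the phosphorane carbon of 3,5-bis(benzyloxy)-2-[2-(benzyloxy)-2-(triphenyl-λ5-phosphanylidene)acetyl]-4,6-dimethoxyphenyl 3,4-bis(benzyloxy)benzoate A4 attacks the ester carbonyl on O1 in an intramolecular Wittig olefination. The product would be 3,5,7-tris(benzyloxy)-2-[3,4-bis(benzyloxy)phenyl]-6,8-dimethoxy-4H-chromen-4-one A3.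

- For: A3 is the fully benzylated target at the final oxidation level, so a single hydrogenolysis finishes the synthesis. That is one step fewer after ring closure than in the chosen route, and no transition metal is needed; on the endgame this plan is ahead.
- Against: the ylide of A4 is keto-stabilised and fully substituted at carbon, the least nucleophilic kind. It has to attack an ester, the least reactive Wittig acceptor, so acyl transfer without olefination is the likely diversion.
- Against: A4 needs a pentaoxygenated aryl ketone in which the C5 and C8a oxygens already differ (one benzylated, one aroylated). It also needs an α-alkoxy phosphonium precursor that would come from a labile α-halo-α-alkoxy ketone.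
- Comparison: the step saved at the end is spent several times over in making A4. The chosen route trades the shorter endgame for a ring A piece that needs no differentiation.

Alternative 3: The disconnections are C4a–C4, C4–C3 and O1–C2. In the forward direction the iodide 5-(benzyloxy)-2-iodo-4,6-dimethoxybenzene-1,3-diol A6 and the alkyne 1,2-bis(benzyloxy)-4-ethynylbenzene A7 are joined by a carbonylative Sonogashira coupling: zerovalent palladium inserts into the C–I bond of A6, the carbonyl group and alkyne A7 are taken up to give the ynone, and either ortho hydroxyl then adds 6-endo to the triple bond. The product would be 7-(benzyloxy)-2-[3,4-bis(benzyloxy)phenyl]-5-hydroxy-6,8-dimethoxy-4H-chromen-4-one A5.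

- For: it is the most convergent plan, with three components, two carbon–carbon bonds and ring C formed in one flask. It uses the same local symmetry as the chosen route, alkyne A7 is a stable and easily made partner, and the free C5 hydroxyl is delivered without any halogen exchange. On convergence it is clearly ahead.
- Against: A5 has no oxygen at C3. Converting a flavone into a flavonol on an electron-rich, polyoxygenated substrate needs protection of the C5 hydroxyl and a C3 oxidation by enolate hydroxylation or epoxidation, which costs two to three uncertain steps.
- Against: A6 is an air-sensitive, doubly ortho-substituted, electron-rich iodide. Oxidative addition to zerovalent palladium is slow for it, direct coupling of A6 with A7 without carbonyl insertion competes, and 5-exo closure to the five-membered benzofuranone competes with the 6-endo mode.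
- Comparison: the chosen route is less convergent but carries the C3 oxygen from the start and has no ring-size ambiguity in the closure.

Key step: step 7

Assumption: compound 12 is written as its chelated enol; a 2-alkoxy-1,3-diketone with a twisted aroyl group may sit largely in the diketo form, which changes nothing because base gives the same enolate from either tautomer, and compounds 1, 6 and 8 are taken as commercial.

## Route

Step 1
Reactants: 1 syringic acid (4-hydroxy-3,5-dimethoxybenzoic acid)
Product: 3 4-(benzyloxy)-3,5-dimethoxybenzoic acid, via benzyl 4-(benzyloxy)-3,5-dimethoxybenzoate 2 (not isolated)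
Conditions: BnBr (2.5 equiv), K2CO3, DMF, 60 °C; then NaOH, MeOH/H2O, 70 °C; then HCl to pH 2
Reagents that add atoms: benzyl bromide, BrCc1ccccc1; sodium hydroxide, [Na+].[OH-]
Why: Williamson alkylation of the phenoxide and the carboxylate, then saponification of the unhindered benzyl ester in the same flask. Acyl–oxygen cleavage places the hydroxide oxygen in the carboxyl group and releases benzyl alcohol. The aryl benzyl ether is inert to hydroxide, so only the ester is cleaved.

Step 2
Reactants: 3 4-(benzyloxy)-3,5-dimethoxybenzoic acid
Product: 4 4-(benzyloxy)-2,6-dibromo-3,5-dimethoxybenzoic acid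
Conditions: Br2 (3 equiv), NaOAc, AcOH, 60 °C, dark; Na2S2O3 quench
Reagents that add atoms: bromine, BrBr
Why: Electrophilic aromatic bromination at the only two ring hydrogens, each ortho to one methoxyl and para to the other, so regiochemistry is not in question. Acetate takes up the HBr, which should protect the benzyl ether.

Step 3
Reactants: 4 4-(benzyloxy)-2,6-dibromo-3,5-dimethoxybenzoic acid
Product: 5 4-(benzyloxy)-2,6-dibromo-3,5-dimethoxybenzoyl chloride
Conditions: (COCl)2, DMF (cat.), CH2Cl2, 0 °C to rt; concentrate and use crude
Reagents that add atoms: oxalyl chloride, ClC(=O)C(=O)Cl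
Why: Acid chloride formation through the Vilsmeier-type chloroiminium reagent, which activates the carboxyl at oxygen and is therefore little affected by the two ortho bromines. Benzyl and methyl ethers tolerate these conditions.

Step 4
Reactants: 6 benzyloxyacetyl chloride
Product: 7 2-(benzyloxy)-N-methoxy-N-methylacetamide
Conditions: MeNH(OMe)·HCl, K2CO3, CH2Cl2/H2O, 0 °C to rt
Reagents that add atoms: N,O-dimethylhydroxylamine hydrochloride, CNOC.Cl
Why: Schotten–Baumann amidation of an unhindered acid chloride gives the Weinreb amide.

Step 5
Reactants: 8 4-bromo-1,2-bis(benzyloxy)benzene; 7 2-(benzyloxy)-N-methoxy-N-methylacetamide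
Product: 10 2-(benzyloxy)-1-[3,4-bis(benzyloxy)phenyl]ethan-1-one, via [3,4-bis(benzyloxy)phenyl]lithium 9 (not isolated)
Conditions: n-BuLi, THF, −78 °C; then 7, −78 to 0 °C; then 1 M HCl
Reagents that add atoms: none
Why: Bromine–lithium exchange followed by a Weinreb ketone synthesis. The chelated tetrahedral adduct survives until the quench, so no second addition occurs, and the cold exchange outruns benzylic deprotonation.

Step 6
Reactants: 10 2-(benzyloxy)-1-[3,4-bis(benzyloxy)phenyl]ethan-1-one; 5 4-(benzyloxy)-2,6-dibromo-3,5-dimethoxybenzoyl chloride
Product: 12 (E)-2-(benzyloxy)-3-[3,4-bis(benzyloxy)phenyl]-1-[4-(benzyloxy)-2,6-dibromo-3,5-dimethoxyphenyl]-3-hydroxyprop-2-en-1-one (chelated enol of the 1,3-diketone), via lithium (Z)-2-(benzyloxy)-1-[3,4-bis(benzyloxy)phenyl]ethen-1-olate 11 (not isolated)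
Conditions: LiN(SiMe3)2 (2.2 equiv), THF, −78 °C; then 5, −78 °C to rt; then 1 M HCl
Reagents that add atoms: none
Why: Claisen-type C-acylation of a ketone lithium enolate by an aroyl chloride. The tightly bound lithium enolate in THF favours attack through carbon, and the second equivalent of base removes the more acidic diketone proton and so pulls the reaction forward. The acid chloride has no α-hydrogen and cannot divert to a ketene.

Step 7
Reactants: 12 (E)-2-(benzyloxy)-3-[3,4-bis(benzyloxy)phenyl]-1-[4-(benzyloxy)-2,6-dibromo-3,5-dimethoxyphenyl]-3-hydroxyprop-2-en-1-one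
Product: 13 3,7-bis(benzyloxy)-2-[3,4-bis(benzyloxy)phenyl]-5-bromo-6,8-dimethoxy-4H-chromen-4-one
Conditions: CuI (10 mol%), 1,10-phenanthroline (20 mol%), Cs2CO3 (2 equiv), dry DMF, 90 °C, argon
Reagents that add atoms: none
Why: Carbonate deprotonates 12 to the diketone enolate, which binds phenanthroline-ligated monovalent copper through the oxygen on the ring B side; rotation about the C3–C4 bond swings the dibromoaryl ring toward that oxygen, and the metal inserts into the adjacent ortho C–Br bond to give a seven-membered trivalent-copper metallacycle. C–O reductive elimination contracts this to the six-membered pyranone, forming O1–C8a and returning monovalent copper. The closest known reaction type is the CuI-catalysed intramolecular Ullmann-type O-arylation of 1-(2-haloaryl)-1,3-diketones to flavones. Ring C closes in a formally 6-exo-trig mode, by attack of oxygen on the aryl ipso carbon with bromide leaving outside the new ring, and no stereocenter is formed. O-arylation is required over C-arylation, and ring size secures it, because the central carbon or the C4 oxygen could only close a four-membered ring. No choice between the two bromines is needed, since the mirror plane through C4a and C7 of the syringoyl ring makes them equivalent. Reaction should stop after one closure, because the enolate oxygen is then used up and the surviving C5–Br has no intramolecular partner. The E geometry of the chelated enol already places the nucleophilic oxygen cis to the aroyl group, so no double-bond isomerisation is required.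

Step 8
Reactants: 13 3,7-bis(benzyloxy)-2-[3,4-bis(benzyloxy)phenyl]-5-bromo-6,8-dimethoxy-4H-chromen-4-one
Product: 14 3,7-bis(benzyloxy)-2-[3,4-bis(benzyloxy)phenyl]-5-hydroxy-6,8-dimethoxy-4H-chromen-4-one
Conditions: CuI (10 mol%), N,N'-bis(4-hydroxy-2,6-dimethylphenyl)oxalamide (10 mol%), LiOH·H2O (3 equiv), DMSO/H2O 4:1, 80 °C, argon; then 1 M HCl
Reagents that add atoms: lithium hydroxide monohydrate, [Li+].[OH-].O
Why: CuI-catalysed Ullmann-type hydroxylation of an aryl bromide; the peri C4 carbonyl activates the C5–Br bond and can pre-coordinate the metal next to it. The product phenoxide is held by the carbonyl and is inert to further reaction. Once the bromide has been exchanged, both ortho oxygens of any ring-opened form are equivalent, so the acidic work-up should re-close it to the same flavone.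

Step 9
Reactants: 14 3,7-bis(benzyloxy)-2-[3,4-bis(benzyloxy)phenyl]-5-hydroxy-6,8-dimethoxy-4H-chromen-4-one
Product: 15 2-(3,4-dihydroxyphenyl)-3,5,7-trihydroxy-6,8-dimethoxy-4H-chromen-4-one (3,5,7,3',4'-pentahydroxy-6,8-dimethoxyflavone)
Conditions: H2 (1 atm), 10% Pd/C, THF/MeOH, rt; filter and concentrate under argon
Reagents that add atoms: none
Why: Catalytic hydrogenolysis of the four O-benzyl bonds under neutral conditions. The methyl ethers and the chromone are untouched at 1 atm and room temperature, and no aryl halide remains to interfere.

## Compound list

1 | syringic acid (4-hydroxy-3,5-dimethoxybenzoic acid) | COc1cc(C(=O)O)cc(OC)c1O | starting material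
2 | benzyl 4-(benzyloxy)-3,5-dimethoxybenzoate | COc1cc(C(=O)OCc2ccccc2)cc(OC)c1OCc1ccccc1 | intermediate
3 | 4-(benzyloxy)-3,5-dimethoxybenzoic acid | COc1cc(C(=O)O)cc(OC)c1OCc1ccccc1 | intermediate
4 | 4-(benzyloxy)-2,6-dibromo-3,5-dimethoxybenzoic acid | COc1c(Br)c(C(=O)O)c(Br)c(OC)c1OCc1ccccc1 | intermediate
5 | 4-(benzyloxy)-2,6-dibromo-3,5-dimethoxybenzoyl chloride | COc1c(Br)c(C(Cl)=O)c(Br)c(OC)c1OCc1ccccc1 | intermediate
6 | benzyloxyacetyl chloride | ClC(=O)COCc1ccccc1 | starting material
7 | 2-(benzyloxy)-N-methoxy-N-methylacetamide | CON(C)C(=O)COCc1ccccc1 | intermediate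
8 | 4-bromo-1,2-bis(benzyloxy)benzene | Brc1ccc(OCc2ccccc2)c(OCc2ccccc2)c1 | starting material
9 | [3,4-bis(benzyloxy)phenyl]lithium | [Li]c1ccc(OCc2ccccc2)c(OCc2ccccc2)c1 | intermediate
10 | 2-(benzyloxy)-1-[3,4-bis(benzyloxy)phenyl]ethan-1-one | O=C(COCc1ccccc1)c1ccc(OCc2ccccc2)c(OCc2ccccc2)c1 | intermediate
11 | lithium (Z)-2-(benzyloxy)-1-[3,4-bis(benzyloxy)phenyl]ethen-1-olate | [Li+].[O-]/C(=C\OCc1ccccc1)c1ccc(OCc2ccccc2)c(OCc2ccccc2)c1 | intermediate
12 | (E)-2-(benzyloxy)-3-[3,4-bis(benzyloxy)phenyl]-1-[4-(benzyloxy)-2,6-dibromo-3,5-dimethoxyphenyl]-3-hydroxyprop-2-en-1-one (chelated enol of the 1,3-diketone) | O=C(c1c(Br)c(OC)c(OCc2ccccc2)c(OC)c1Br)/C(OCc1ccccc1)=C(\O)c1ccc(OCc2ccccc2)c(OCc2ccccc2)c1 | intermediate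
13 | 3,7-bis(benzyloxy)-2-[3,4-bis(benzyloxy)phenyl]-5-bromo-6,8-dimethoxy-4H-chromen-4-one | COc1c(OCc2ccccc2)c(OC)c2oc(-c3ccc(OCc4ccccc4)c(OCc4ccccc4)c3)c(OCc3ccccc3)c(=O)c2c1Br | intermediate
14 | 3,7-bis(benzyloxy)-2-[3,4-bis(benzyloxy)phenyl]-5-hydroxy-6,8-dimethoxy-4H-chromen-4-one | COc1c(OCc2ccccc2)c(OC)c2oc(-c3ccc(OCc4ccccc4)c(OCc4ccccc4)c3)c(OCc3ccccc3)c(=O)c2c1O | intermediate
15 | 2-(3,4-dihydroxyphenyl)-3,5,7-trihydroxy-6,8-dimethoxy-4H-chromen-4-one | COc1c(O)c(OC)c2oc(-c3ccc(O)c(O)c3)c(O)c(=O)c2c1O | target

## Step count and least certain steps

Total: 9 steps. Longest linear sequence: 7 steps (steps 1, 2, 3, 6, 7, 8, 9 from compound 1). The branch from compound 6 joins at step 6 after two steps.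

**Step 7 (key step).** The most likely failure is slow insertion of copper into a C–Br bond that is flanked by a methoxyl and by the twisted ketone. During the long heating this would let base-induced retro-Claisen cleavage of the diketone or reductive loss of bromine take over. The fallback gives up the O-arylation and closes ring C by the classical dehydration of a phenol onto the diketone. The oxygen is put in at the acid stage, where the neighbouring carboxylate assists copper substitution and there is no base-sensitive diketone. It sets out from 4 and returns at 14, replacing steps 3, 6, 7 and 8. Acid 4 is heated with CuSO4 (cat.) in aqueous NaOH at 100 °C and acidified cold, to give 4-(benzyloxy)-2,6-dihydroxy-3,5-dimethoxybenzoic acid F1. Acetone, SOCl2 and DMAP (cat.) in DME then tie the carboxyl and one phenol together as 7-(benzyloxy)-5-hydroxy-6,8-dimethoxy-2,2-dimethyl-4H-1,3-benzodioxin-4-one F2. Chloromethyl methyl ether and iPr2NEt in CH2Cl2 cap the remaining phenol as 7-(benzyloxy)-6,8-dimethoxy-5-(methoxymethoxy)-2,2-dimethyl-4H-1,3-benzodioxin-4-one F3. Enolate 11, from 10 and LiN(SiMe3)2 (2.2 equiv) in THF at −78 °C, adds to the lactone carbonyl of F3 and the ring opens with loss of acetone, which should give 2-(benzyloxy)-1-[4-(benzyloxy)-2-hydroxy-3,5-dimethoxy-6-(methoxymethoxy)phenyl]-3-[3,4-bis(benzyloxy)phenyl]propane-1,3-dione F4. Warming F4 with HCl in MeOH at 60 °C removes the methoxymethyl group and cyclodehydrates to 14; either phenol may close, because both give the same product.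

**Step 6.** The acyl group of 5 lies perpendicular to its ring, so both faces of the carbonyl are shielded by the ortho bromines. C-acylation may then be slower than O-acylation of the enolate or simple proton transfer, leaving enol ester and recovered ketone. The fallback changes the electrophile to an aldehyde, which is far less shielded, and restores the oxidation level afterwards. It sets out from 5 and returns at 12. LiAlH(OtBu)3 in THF at −78 °C reduces 5 to 4-(benzyloxy)-2,6-dibromo-3,5-dimethoxybenzaldehyde F5. Aldol addition of enolate 11 to F5 at −78 °C gives 2-(benzyloxy)-1-[3,4-bis(benzyloxy)phenyl]-3-[4-(benzyloxy)-2,6-dibromo-3,5-dimethoxyphenyl]-3-hydroxypropan-1-one F6 as a mixture of diastereomers, which does not matter because both stereocenters are lost in the next operation. Dess–Martin periodinane with NaHCO3 in CH2Cl2 then oxidises F6 to 12.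

**Step 8.** Hydroxide can add to C2 of the chromone and open ring C. The opened diketone can re-close, but it can also fragment by retro-Claisen cleavage, and the doubly ortho-substituted C5–Br bond may react too slowly to outrun this. The fallback removes the nucleophile altogether. It sets out from 13 and returns at 14. Miyaura borylation of 13 with B2pin2, Pd(OAc)2 (5 mol%), SPhos (10 mol%) and KOAc in dioxane at 90 °C gives 3,7-bis(benzyloxy)-2-[3,4-bis(benzyloxy)phenyl]-6,8-dimethoxy-5-(4,4,5,5-tetramethyl-1,3,2-dioxaborolan-2-yl)-4H-chromen-4-one F7. Oxidation of the C–B bond of F7 with NaBO3·4H2O in THF/H2O at room temperature gives 14.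

**Step 2.** The second bromination has to enter a ring that already carries one bromine and whose methoxyls are twisted out of conjugation, so it may stall at the monobromide. Forcing it invites ipso attack at C1 with loss of CO2, or cleavage of the benzyl ether by HBr. The fallback brominates at the ester stage, where decarboxylation is impossible and harsher conditions can be used. It sets out from 2, isolated after the alkylation of step 1 instead of being saponified, and returns at 4. Br2 (3 equiv) and NaOAc in AcOH at 70 °C give benzyl 4-(benzyloxy)-2,6-dibromo-3,5-dimethoxybenzoate F8. The hindered ester of F8 is cleaved with anhydrous hydroxide (KOtBu/H2O 2:1, THF/DMSO, rt) and the mixture is acidified to give 4.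

## Further compounds

F1 | step 7 | 4-(benzyloxy)-2,6-dihydroxy-3,5-dimethoxybenzoic acid | COc1c(O)c(C(=O)O)c(O)c(OC)c1OCc1ccccc1
F2 | step 7 | 7-(benzyloxy)-5-hydroxy-6,8-dimethoxy-2,2-dimethyl-4H-1,3-benzodioxin-4-one | CC1(C)OC(=O)c2c(O)c(OC)c(OCc3ccccc3)c(OC)c2O1
F3 | step 7 | 7-(benzyloxy)-6,8-dimethoxy-5-(methoxymethoxy)-2,2-dimethyl-4H-1,3-benzodioxin-4-one | CC1(C)OC(=O)c2c(OCOC)c(OC)c(OCc3ccccc3)c(OC)c2O1
F4 | step 7 | 2-(benzyloxy)-1-[4-(benzyloxy)-2-hydroxy-3,5-dimethoxy-6-(methoxymethoxy)phenyl]-3-[3,4-bis(benzyloxy)phenyl]propane-1,3-dione (racemic, tautomerising) | O=C(c1c(O)c(OC)c(OCc2ccccc2)c(OC)c1OCOC)C(OCc1ccccc1)C(=O)c1ccc(OCc2ccccc2)c(OCc2ccccc2)c1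
F5 | step 6 | 4-(benzyloxy)-2,6-dibromo-3,5-dimethoxybenzaldehyde | COc1c(Br)c(C=O)c(Br)c(OC)c1OCc1ccccc1
F6 | step 6 | 2-(benzyloxy)-1-[3,4-bis(benzyloxy)phenyl]-3-[4-(benzyloxy)-2,6-dibromo-3,5-dimethoxyphenyl]-3-hydroxypropan-1-one (mixture of racemic diastereomers) | OC(c1c(Br)c(OC)c(OCc2ccccc2)c(OC)c1Br)C(OCc1ccccc1)C(=O)c1ccc(OCc2ccccc2)c(OCc2ccccc2)c1
F7 | step 8 | 3,7-bis(benzyloxy)-2-[3,4-bis(benzyloxy)phenyl]-6,8-dimethoxy-5-(4,4,5,5-tetramethyl-1,3,2-dioxaborolan-2-yl)-4H-chromen-4-one | COc1c(OCc2ccccc2)c(OC)c2oc(-c3ccc(OCc4ccccc4)c(OCc4ccccc4)c3)c(OCc3ccccc3)c(=O)c2c1B1OC(C)(C)C(C)(C)O1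
F8 | step 2 | benzyl 4-(benzyloxy)-2,6-dibromo-3,5-dimethoxybenzoate | COc1c(Br)c(C(=O)OCc2ccccc2)c(Br)c(OC)c1OCc1ccccc1
A1 | alternative 1 | trans-5,7-bis(benzyloxy)-2-[3,4-bis(benzyloxy)phenyl]-3-hydroxy-6,8-dimethoxychroman-4-one (racemic, 2R,3R enantiomer drawn) | O=C1c2c(OCc3ccccc3)c(OC)c(OCc3ccccc3)c(OC)c2O[C@H](c2ccc(OCc3ccccc3)c(OCc3ccccc3)c2)[C@H]1O
A2 | alternative 1 | 2-[3,5-bis(benzyloxy)-2-formyl-4,6-dimethoxyphenoxy]-2-[3,4-bis(benzyloxy)phenyl]acetaldehyde (racemic) | O=Cc1c(OCc2ccccc2)c(OC)c(OCc2ccccc2)c(OC)c1OC(C=O)c1ccc(OCc2ccccc2)c(OCc2ccccc2)c1
A3 | alternative 2 | 3,5,7-tris(benzyloxy)-2-[3,4-bis(benzyloxy)phenyl]-6,8-dimethoxy-4H-chromen-4-one | COc1c(OCc2ccccc2)c(OC)c2oc(-c3ccc(OCc4ccccc4)c(OCc4ccccc4)c3)c(OCc3ccccc3)c(=O)c2c1OCc1ccccc1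
A4 | alternative 2 | 3,5-bis(benzyloxy)-2-[2-(benzyloxy)-2-(triphenyl-λ5-phosphanylidene)acetyl]-4,6-dimethoxyphenyl 3,4-bis(benzyloxy)benzoate | O=C(Oc1c(OC)c(OCc2ccccc2)c(OC)c(OCc2ccccc2)c1C(=O)C(OCc1ccccc1)=P(c1ccccc1)(c1ccccc1)c1ccccc1)c1ccc(OCc2ccccc2)c(OCc2ccccc2)c1
A5 | alternative 3 | 7-(benzyloxy)-2-[3,4-bis(benzyloxy)phenyl]-5-hydroxy-6,8-dimethoxy-4H-chromen-4-one | COc1c(OCc2ccccc2)c(OC)c2oc(-c3ccc(OCc4ccccc4)c(OCc4ccccc4)c3)cc(=O)c2c1O
A6 | alternative 3 | 5-(benzyloxy)-2-iodo-4,6-dimethoxybenzene-1,3-diol | Oc1c(I)c(O)c(OC)c(OCc2ccccc2)c1OC
A7 | alternative 3 | 1,2-bis(benzyloxy)-4-ethynylbenzene | C#Cc1ccc(OCc2ccccc2)c(OCc2ccccc2)c1
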